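**Strategy.** Moracin Q is cut at the furan C2=C3 bond. That bond lies between C3a of ring A and C2, which carries the resorcinol ring B, while O1 sits on C7a next to C3a. An ester on the C7a oxygen can therefore hold the ring B carbonyl carbon (future C2) beside a phosphonium ylide carbon on C3a (future C3). One intramolecular Wittig olefination then forms C2=C3, closes the furan and unites both aryl rings. The precursor is a 2-(aroyloxy)benzyl triphenylphosphonium salt carrying OBn (C6), OMe (C5) and the C4 side chain as a dioxolane; it is generated in the flask from a 2-hydroxybenzyl phosphonium iodide and 3,5-bis(benzyloxy)benzoyl chloride.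

Key step: step 10

Remarks on the chemistry:
- 3-Bromo-4,5-dihydroxybenzaldehyde is taken as purchasable; it is otherwise one demethylation (AlCl3, pyridine) from 5-bromovanillin.
- The phosphonium salts are carried as iodides, because the salt is made without acid from a Mannich base methiodide, so the dioxolane never meets a strong acid.
- The oxanyl (THP) acetals 6 and 8 are racemic; the target has no stereocentre.

**Route**

Step 1
Reactants: 1 3-bromo-4,5-dihydroxybenzaldehyde
Product: 2 3-bromo-5-hydroxy-4-methoxybenzaldehyde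
Conditions: MeI (1.05 equiv), Li2CO3 (1.1 equiv), DMF, 40 °C
Reagents that add atoms: iodomethane, CI
Why: Regioselective Williamson etherification: the 4-OH, para to the formyl group and ortho to bromine, is the more acidic phenol, so its lithium phenoxide should be the one that is methylated.

Step 2
Reactants: 2 3-bromo-5-hydroxy-4-methoxybenzaldehyde
Product: 3 3-(benzyloxy)-5-bromo-4-methoxybenzaldehyde
Conditions: BnBr, K2CO3, DMF, rt
Reagents that add atoms: benzyl bromide, BrCc1ccccc1
Why: Williamson etherification of the one remaining phenol, which fixes the future C6 oxygen as a benzyl ether that lasts until the final hydrogenolysis.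

Step 3
Reactants: 3 3-(benzyloxy)-5-bromo-4-methoxybenzaldehyde
Product: 5 3-(benzyloxy)-5-bromo-4-methoxyphenol, via aryl formate 4 (not isolated)
Conditions: mCPBA, CH2Cl2, 0 °C → rt; then K2CO3 (cat.), MeOH, rt
Reagents that add atoms: 3-chloroperbenzoic acid (mCPBA), OOC(=O)c1cccc(Cl)c1
Why: Baeyer–Villiger (Dakin-type) oxidation: the alkoxy-substituted aryl group migrates in the peracid adduct, and the formate is removed by transesterification to leave the phenol that becomes O1.

Step 4
Reactants: 5 3-(benzyloxy)-5-bromo-4-methoxyphenol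
Product: 6 2-[3-(benzyloxy)-5-bromo-4-methoxyphenoxy]oxane (racemic)
Conditions: 3,4-dihydro-2H-pyran, PPTS (cat.), CH2Cl2, rt
Reagents that add atoms: 3,4-dihydro-2H-pyran, C1=COCCC1
Why: Acid-catalysed addition of the phenol to the enol ether (tetrahydropyranylation) gives a base-stable acetal that masks the acidic OH during the enolate coupling; its acetal carbon is a temporary, racemic stereocentre.

Step 5
Reactants: 6 2-[3-(benzyloxy)-5-bromo-4-methoxyphenoxy]oxane; 7 3-methylbutan-2-one
Product: 8 1-[3-(benzyloxy)-2-methoxy-5-(oxan-2-yloxy)phenyl]-3-methylbutan-2-one (racemic)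
Conditions: Pd2(dba)3 (1.5 mol%), Xantphos (3.6 mol%), NaOtBu (1.3 equiv), 7 (2.5 equiv), toluene, 80 °C
Reagents that add atoms: none
Why: Palladium-catalysed ketone α-arylation (Buchwald–Hartwig type): the aryl bromide adds oxidatively to zerovalent palladium and couples with the less hindered methyl-side enolate, while excess ketone and the ortho-methoxy group should hold back a second arylation.

Step 6
Reactants: 8 1-[3-(benzyloxy)-2-methoxy-5-(oxan-2-yloxy)phenyl]-3-methylbutan-2-one
Product: 9 3-(benzyloxy)-4-methoxy-5-{[2-(propan-2-yl)-1,3-dioxolan-2-yl]methyl}phenol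
Conditions: ethylene glycol (10 equiv), p-TsOH·H2O (5 mol%), toluene, reflux, Dean–Stark
Reagents that add atoms: ethane-1,2-diol, OCCO
Why: Acid-catalysed ketalisation with azeotropic removal of water; the same acid and the excess diol cleave the oxanyl acetal by transacetalisation, so the phenol is set free in the same operation.

Step 7
Reactants: 9 3-(benzyloxy)-4-methoxy-5-{[2-(propan-2-yl)-1,3-dioxolan-2-yl]methyl}phenol
Product: 10 5-(benzyloxy)-2-[(dimethylamino)methyl]-4-methoxy-3-{[2-(propan-2-yl)-1,3-dioxolan-2-yl]methyl}phenol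
Conditions: Me2NCH2NMe2 (1.3 equiv), 1,4-dioxane, 90 °C
Reagents that add atoms: bis(dimethylamino)methane, CN(C)CN(C)C
Why: Phenol Mannich reaction (ortho-aminomethylation through a hydrogen-bonded iminium–phenoxide pair): the para carbon is blocked by OMe, and of the two ortho carbons the one para to OBn should react, because the other lies between two oxygen substituents, the site that resorcinol-type rings avoid.

Step 8
Reactants: 10 5-(benzyloxy)-2-[(dimethylamino)methyl]-4-methoxy-3-{[2-(propan-2-yl)-1,3-dioxolan-2-yl]methyl}phenol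
Product: 12 [4-(benzyloxy)-2-hydroxy-5-methoxy-6-{[2-(propan-2-yl)-1,3-dioxolan-2-yl]methyl}benzyl]triphenylphosphonium iodide, via ammonium iodide 11 (not isolated)
Conditions: MeI (1.05 equiv), MeCN, rt; then PPh3 (1.5 equiv), MeCN, reflux
Reagents that add atoms: iodomethane, CI; triphenylphosphine, c1ccc(cc1)P(c1ccccc1)c1ccccc1
Why: N-Quaternisation followed by elimination–addition: on heating the 2-hydroxybenzyl trimethylammonium salt loses trimethylamine to an ortho-quinone methide that triphenylphosphine traps by conjugate addition, so the salt forms without acid and the dioxolane is left intact.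

Step 9
Reactants: 13 3,5-bis(benzyloxy)benzoic acid
Product: 14 3,5-bis(benzyloxy)benzoyl chloride
Conditions: (COCl)2 (1.5 equiv), DMF (cat.), CH2Cl2, 0 °C → rt; evaporate
Reagents that add atoms: oxalyl chloride, ClC(=O)C(=O)Cl
Why: Acyl chloride formation through the catalytic chloroiminium (Vilsmeier-type) species; the benzyl ethers are inert and the crude chloride is used at once.

Step 10
Reactants: 12 [4-(benzyloxy)-2-hydroxy-5-methoxy-6-{[2-(propan-2-yl)-1,3-dioxolan-2-yl]methyl}benzyl]triphenylphosphonium iodide; 14 3,5-bis(benzyloxy)benzoyl chloride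
Product: 16 6-(benzyloxy)-2-[3,5-bis(benzyloxy)phenyl]-5-methoxy-4-{[2-(propan-2-yl)-1,3-dioxolan-2-yl]methyl}-1-benzofuran, via ester phosphonium iodide 15 (not isolated)
Conditions: 14 (1.05 equiv), Et3N (3.5 equiv), toluene, 0 °C → rt, 1 h; then reflux
Reagents that add atoms: none
Why: Triethylamine first mediates O-acylation of the phenol of 12 by 14 to give ester 15 and then reversibly deprotonates the benzylic CH2–P carbon; the ylide carbon (future C3) adds to the ester carbonyl carbon (future C2) and the oxaphosphetane collapses with loss of Ph3PO, which forms the C2=C3 bond. This is the known intramolecular Wittig olefination of 2-acyloxybenzyl phosphonium salts to 2-substituted benzofurans. The furan closes in a 5-exo-trig mode, because the ylide carbon on C3a and the carbonyl on the C7a oxygen are held ortho to each other on ring A. No stereocentre is formed, and aromatisation of the benzofuran drives the otherwise slow olefination of an ester. The step needs the ylide to choose the ester carbonyl over the side-chain carbonyl (which would close an indene) and needs O- over C-acylation: the dioxolane removes the first competitor, and one equivalent of 14 added cold before heating secures the second.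

Step 11
Reactants: 16 6-(benzyloxy)-2-[3,5-bis(benzyloxy)phenyl]-5-methoxy-4-{[2-(propan-2-yl)-1,3-dioxolan-2-yl]methyl}-1-benzofuran
Product: 18 moracin Q, via ketal triol 17 (not isolated)
Conditions: H2 (1 atm), Pd/C (10 wt% Pd), EtOAc–MeOH, rt; filter; then 1 M HCl, THF, rt
Reagents that add atoms: water, O
Why: Hydrogenolysis of the three aryl benzyl ethers over palladium on carbon, then acid-catalysed hydrolysis of the dioxolane in the filtrate; at one atmosphere and room temperature the benzofuran and the later-released aliphatic ketone should not be reduced.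

**Compound list**

1 | 3-bromo-4,5-dihydroxybenzaldehyde | O=Cc1cc(O)c(O)c(Br)c1 | starting material
2 | 3-bromo-5-hydroxy-4-methoxybenzaldehyde | COc1c(O)cc(C=O)cc1Br | intermediate
3 | 3-(benzyloxy)-5-bromo-4-methoxybenzaldehyde | COc1c(OCc2ccccc2)cc(C=O)cc1Br | intermediate
4 | 3-(benzyloxy)-5-bromo-4-methoxyphenyl formate | COc1c(OCc2ccccc2)cc(OC=O)cc1Br | intermediate
5 | 3-(benzyloxy)-5-bromo-4-methoxyphenol | COc1c(OCc2ccccc2)cc(O)cc1Br | intermediate
6 | 2-[3-(benzyloxy)-5-bromo-4-methoxyphenoxy]oxane (racemic) | COc1c(OCc2ccccc2)cc(OC2CCCCO2)cc1Br | intermediate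
7 | 3-methylbutan-2-one | CC(C)C(C)=O | starting material
8 | 1-[3-(benzyloxy)-2-methoxy-5-(oxan-2-yloxy)phenyl]-3-methylbutan-2-one (racemic) | COc1c(OCc2ccccc2)cc(OC2CCCCO2)cc1CC(=O)C(C)C | intermediate
9 | 3-(benzyloxy)-4-methoxy-5-{[2-(propan-2-yl)-1,3-dioxolan-2-yl]methyl}phenol | COc1c(OCc2ccccc2)cc(O)cc1CC1(C(C)C)OCCO1 | intermediate
10 | 5-(benzyloxy)-2-[(dimethylamino)methyl]-4-methoxy-3-{[2-(propan-2-yl)-1,3-dioxolan-2-yl]methyl}phenol | COc1c(OCc2ccccc2)cc(O)c(CN(C)C)c1CC1(C(C)C)OCCO1 | intermediate
11 | [4-(benzyloxy)-2-hydroxy-5-methoxy-6-{[2-(propan-2-yl)-1,3-dioxolan-2-yl]methyl}phenyl]-N,N,N-trimethylmethanaminium iodide | COc1c(OCc2ccccc2)cc(O)c(C[N+](C)(C)C)c1CC1(C(C)C)OCCO1.[I-] | intermediate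
12 | [4-(benzyloxy)-2-hydroxy-5-methoxy-6-{[2-(propan-2-yl)-1,3-dioxolan-2-yl]methyl}benzyl]triphenylphosphonium iodide | COc1c(OCc2ccccc2)cc(O)c(C[P+](c2ccccc2)(c2ccccc2)c2ccccc2)c1CC1(C(C)C)OCCO1.[I-] | intermediate
13 | 3,5-bis(benzyloxy)benzoic acid | OC(=O)c1cc(OCc2ccccc2)cc(OCc2ccccc2)c1 | starting material
14 | 3,5-bis(benzyloxy)benzoyl chloride | ClC(=O)c1cc(OCc2ccccc2)cc(OCc2ccccc2)c1 | intermediate
15 | [4-(benzyloxy)-2-{[3,5-bis(benzyloxy)benzoyl]oxy}-5-methoxy-6-{[2-(propan-2-yl)-1,3-dioxolan-2-yl]methyl}benzyl]triphenylphosphonium iodide | COc1c(OCc2ccccc2)cc(OC(=O)c2cc(OCc3ccccc3)cc(OCc3ccccc3)c2)c(C[P+](c2ccccc2)(c2ccccc2)c2ccccc2)c1CC1(C(C)C)OCCO1.[I-] | intermediate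
16 | 6-(benzyloxy)-2-[3,5-bis(benzyloxy)phenyl]-5-methoxy-4-{[2-(propan-2-yl)-1,3-dioxolan-2-yl]methyl}-1-benzofuran | COc1c(OCc2ccccc2)cc2oc(-c3cc(OCc4ccccc4)cc(OCc4ccccc4)c3)cc2c1CC1(C(C)C)OCCO1 | intermediate
17 | 5-(6-hydroxy-5-methoxy-4-{[2-(propan-2-yl)-1,3-dioxolan-2-yl]methyl}-1-benzofuran-2-yl)benzene-1,3-diol | COc1c(O)cc2oc(-c3cc(O)cc(O)c3)cc2c1CC1(C(C)C)OCCO1 | intermediate
18 | moracin Q (1-[2-(3,5-dihydroxyphenyl)-6-hydroxy-5-methoxy-1-benzofuran-4-yl]-3-methylbutan-2-one) | COc1c(O)cc2oc(-c3cc(O)cc(O)c3)cc2c1CC(=O)C(C)C | target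

**Step count and risks**

Total step count: 11. Longest linear sequence: 10 steps (steps 1 to 8, 10 and 11); step 9 is a one-step side branch.

Steps most likely to fail:

Step 10. Before O-acylation is complete, the phenoxide–phosphonium betaine may expel triphenylphosphine again. The crowded ylide may also be acylated on carbon by leftover acid chloride, or the olefination of the ester may stall between its two ortho neighbours. The fallback builds the furan by a tandem Sonogashira coupling and 5-endo-dig cyclisation; it sets out from phenol 9 and returns at benzofuran 16. Iodination of 9 (N-iodosuccinimide, CH2Cl2, 0 °C) at the ortho carbon para to OBn should give 5-(benzyloxy)-2-iodo-4-methoxy-3-{[2-(propan-2-yl)-1,3-dioxolan-2-yl]methyl}phenol F1. Commercial 3,5-bis(benzyloxy)benzaldehyde is homologated with the Ohira–Bestmann reagent (K2CO3, MeOH) to 1,3-bis(benzyloxy)-5-ethynylbenzene F2. Coupling of F1 with F2 (PdCl2(PPh3)2, CuI, Et3N, DMF, 70 °C) and cyclisation of the resulting 2-alkynylphenol in the same pot should deliver 16.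

Step 7. The iminium ion may attack the ortho carbon between OH and OBn, or a second aminomethylation may follow there. The fallback replaces OH-directed substitution by a bromination that is steered para to OBn, followed by halogen–lithium exchange; it sets out from phenol 9 and returns at Mannich base 10. Protection (SEMCl, iPr2NEt, CH2Cl2) gives (2-{[3-(benzyloxy)-4-methoxy-5-{[2-(propan-2-yl)-1,3-dioxolan-2-yl]methyl}phenoxy]methoxy}ethyl)trimethylsilane F3. Bromination (NBS, MeCN, 0 °C) should then give (2-{[5-(benzyloxy)-2-bromo-4-methoxy-3-{[2-(propan-2-yl)-1,3-dioxolan-2-yl]methyl}phenoxy]methoxy}ethyl)trimethylsilane F4, as the carbon between two ether oxygens is the site that resorcinol diethers leave untouched. Exchange and trapping (n-BuLi, THF, −78 °C; then dimethylmethyleneammonium iodide, Eschenmoser's salt) give 1-[4-(benzyloxy)-5-methoxy-6-{[2-(propan-2-yl)-1,3-dioxolan-2-yl]methyl}-2-{[2-(trimethylsilyl)ethoxy]methoxy}phenyl]-N,N-dimethylmethanamine F5. Fluoride cleavage of the acetal (TBAF, DMPU, 80 °C) returns 10.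

Step 5. The coupling may run through the methine-side enolate, the product enolate may be arylated a second time, or the bromide may be reduced instead of coupled. The fallback builds the chain by epoxide opening and oxidation; it sets out from bromide 6 and returns at ketone 8. Bromine–lithium exchange and copper-catalysed opening of racemic 2-(propan-2-yl)oxirane at its CH2 terminus (n-BuLi, THF, −78 °C; MgBr2·OEt2; CuI (10 mol%), epoxide, −30 → 0 °C) should give 1-[3-(benzyloxy)-2-methoxy-5-(oxan-2-yloxy)phenyl]-3-methylbutan-2-ol F6. Oxidation with Dess–Martin periodinane (NaHCO3, CH2Cl2, rt) gives 8.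

Further compounds
F1 | step 10 | 5-(benzyloxy)-2-iodo-4-methoxy-3-{[2-(propan-2-yl)-1,3-dioxolan-2-yl]methyl}phenol | COc1c(OCc2ccccc2)cc(O)c(I)c1CC1(C(C)C)OCCO1
F2 | step 10 | 1,3-bis(benzyloxy)-5-ethynylbenzene | C#Cc1cc(OCc2ccccc2)cc(OCc2ccccc2)c1
F3 | step 7 | (2-{[3-(benzyloxy)-4-methoxy-5-{[2-(propan-2-yl)-1,3-dioxolan-2-yl]methyl}phenoxy]methoxy}ethyl)trimethylsilane | COc1c(OCc2ccccc2)cc(OCOCC[Si](C)(C)C)cc1CC1(C(C)C)OCCO1
F4 | step 7 | (2-{[5-(benzyloxy)-2-bromo-4-methoxy-3-{[2-(propan-2-yl)-1,3-dioxolan-2-yl]methyl}phenoxy]methoxy}ethyl)trimethylsilane | COc1c(OCc2ccccc2)cc(OCOCC[Si](C)(C)C)c(Br)c1CC1(C(C)C)OCCO1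
F5 | step 7 | 1-[4-(benzyloxy)-5-methoxy-6-{[2-(propan-2-yl)-1,3-dioxolan-2-yl]methyl}-2-{[2-(trimethylsilyl)ethoxy]methoxy}phenyl]-N,N-dimethylmethanamine | COc1c(OCc2ccccc2)cc(OCOCC[Si](C)(C)C)c(CN(C)C)c1CC1(C(C)C)OCCO1
F6 | step 5 | 1-[3-(benzyloxy)-2-methoxy-5-(oxan-2-yloxy)phenyl]-3-methylbutan-2-ol (racemic mixture of diastereomers) | COc1c(OCc2ccccc2)cc(OC2CCCCO2)cc1CC(O)C(C)C
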